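**Plan**

Labels: O1, C2, C3, C3a are the atoms of the 2,3-dihydrobenzofuran; ring A is its benzo ring; ring B is the second resorcinol ring of the seven-membered carbocycle; Ca is the ring methine carrying the 5-formyl-2-hydroxyphenyl group; Cb is the ring methine carrying the 4-hydroxyphenyl group.
Retrosynthesis: cut C3–C3a together with O1–C2 (this opens the seven-membered ring and the dihydrofuran at once and gives the acyclic (E)-4-hydroxystilbene heptaphenol 16), then the stilbene C=C (olefination), then the ring B–Cb bond (Friedel–Crafts), then Ca–Cb (carbene C–H insertion).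
Forward: a temporary 2,3-diaryl-2,3-dihydrobenzofuran ring (9) is made first and opened by ring B; the stilbene arm is attached, the nitrile becomes the aldehyde, the methyl ethers are removed, and one oxidation closes the seven-membered ring (C3–C3a) and the dihydrofuran (O1–C2) in the last step.
Enabling feature: C3 is the vinylogous para position of the 4-hydroxyphenyl group on C2, so oxidation of that one phenol makes C3 an electrophile and C2 a para-quinone-methide carbon; C3a of ring A lies ortho to one ring A hydroxyl and para to the other (a nucleophilic carbon), and the ortho hydroxyl is placed to add to C2.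
Stereochemistry: Ca from the chiral dirhodium catalyst (step 5); Cb by 1,2-induction from Ca in the cation capture (step 6); C3 from Cb/Ca in the seven-membered ring closure and C2 (trans to C3) by the reversible oxa-Michael addition (step 10).

Key step: step 10

Assumption: Rh2(R-PTAD)4 is taken to give the (3R) insertion product 9; if the sense of induction is the opposite, Rh2(S-PTAD)4 is used and nothing else changes.

**Route**

Step 1
Reactants: 1 3-formyl-4-hydroxybenzonitrile; 2 4-methoxybenzyl chloride
Product: 3 3-formyl-4-[(4-methoxybenzyl)oxy]benzonitrile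
Conditions: K2CO3, DMF, 60 °C
Reagents that add atoms: none
Why: Williamson O-alkylation of the acidic cyanophenol (SN2 at the benzylic chloride) installs the 4-methoxybenzyl ether whose CH2 group is the later C–H insertion site and the future Cb.

Step 2
Reactants: 3 3-formyl-4-[(4-methoxybenzyl)oxy]benzonitrile; 4 3,5-dimethoxyphenylmagnesium chloride
Product: 5 rac-3-[(3,5-dimethoxyphenyl)(hydroxy)methyl]-4-[(4-methoxybenzyl)oxy]benzonitrile
Conditions: THF, −78 → −20 °C; aq. NH4Cl
Reagents that add atoms: none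
Why: Grignard 1,2-addition to the aldehyde is much faster than addition to the aryl nitrile at low temperature, and the racemic carbinol centre is removed in step 3.

Step 3
Reactants: 5 rac-3-[(3,5-dimethoxyphenyl)(hydroxy)methyl]-4-[(4-methoxybenzyl)oxy]benzonitrile
Product: 6 3-(3,5-dimethoxybenzoyl)-4-[(4-methoxybenzyl)oxy]benzonitrile
Conditions: Dess–Martin periodinane, CH2Cl2, 23 °C
Reagents that add atoms: none
Why: Dess–Martin oxidation of a diaryl carbinol to the benzophenone should leave the benzylic ether and the nitrile untouched.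

Step 4
Reactants: 6 3-(3,5-dimethoxybenzoyl)-4-[(4-methoxybenzyl)oxy]benzonitrile
Product: 7 3-[(3,5-dimethoxyphenyl)(hydrazinylidene)methyl]-4-[(4-methoxybenzyl)oxy]benzonitrile (E/Z mixture)
Conditions: N2H4·H2O (excess), AcOH (cat.), EtOH, 80 °C
Reagents that add atoms: hydrazine (NN)
Why: Condensation of the diaryl ketone with hydrazine gives the N-unsubstituted hydrazone, the precursor of a diaryldiazomethane, while the electron-rich aryl nitrile should not react under these conditions.

Step 5
Reactants: 7 3-[(3,5-dimethoxyphenyl)(hydrazinylidene)methyl]-4-[(4-methoxybenzyl)oxy]benzonitrile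
Product: 9 (2S,3R)-3-(3,5-dimethoxyphenyl)-2-(4-methoxyphenyl)-2,3-dihydro-1-benzofuran-5-carbonitrile (cis), via diazo compound 8 (not isolated)
Conditions: MnO2 (8 equiv), CH2Cl2, 0 °C; then Rh2(R-PTAD)4 (1 mol %), 0 → 23 °C
Reagents that add atoms: none
Why: MnO2 dehydrogenates the hydrazone to the diaryldiazomethane and the chiral dirhodium tetracarboxylate turns it into a donor/donor carbene that inserts into the neighbouring ArO–CH2–Ar bond (enantioselective intramolecular 1,5 C–H insertion), the catalyst setting C3 (the later Ca) while the cis C2 centre is lost again in step 6.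

Step 6
Reactants: 9 (2S,3R)-3-(3,5-dimethoxyphenyl)-2-(4-methoxyphenyl)-2,3-dihydro-1-benzofuran-5-carbonitrile; 10 diethyl (3,5-dimethoxybenzyl)phosphonate
Product: 11 diethyl {2-[(1S,2R)-2-(5-cyano-2-hydroxyphenyl)-2-(3,5-dimethoxyphenyl)-1-(4-methoxyphenyl)ethyl]-3,5-dimethoxybenzyl}phosphonate
Conditions: TfOH (20 mol %), (CF3)2CHOH, 0 °C, phosphonate in fivefold excess
Reagents that add atoms: none
Why: Acid ionises the benzylic C2–O bond of 9 to a 4-methoxybenzyl cation (the 4-cyanophenol leaving group stays in the molecule as the free phenol) that alkylates the phosphonate arene, used in excess, at the ring carbon ortho to one methoxy group and para to the other (Friedel–Crafts alkylation, arylative ring-opening of a benzylic ether), the new Cb centre being set by 1,2-induction from Ca: in the freely rotating cation the Ca–H bond should eclipse the cation plane (allylic 1,3-strain) and the arene should add anti to the bulkier ortho-oxygenated aryl group, so that the C2 configuration of 9 has no influence on the outcome.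

Step 7
Reactants: 11 diethyl {2-[(1S,2R)-2-(5-cyano-2-hydroxyphenyl)-2-(3,5-dimethoxyphenyl)-1-(4-methoxyphenyl)ethyl]-3,5-dimethoxybenzyl}phosphonate; 12 4-methoxybenzaldehyde
Product: 13 3-[(1R,2S)-2-{2,4-dimethoxy-6-[(E)-2-(4-methoxyphenyl)ethenyl]phenyl}-1-(3,5-dimethoxyphenyl)-2-(4-methoxyphenyl)ethyl]-4-hydroxybenzonitrile
Conditions: KOtBu (3 equiv), THF, 0 → 23 °C; aq. HCl (1 M)
Reagents that add atoms: none
Why: Horner–Wadsworth–Emmons olefination of the benzylic phosphonate carbanion with the aryl aldehyde should give the (E)-stilbene, the phenoxide being a spectator and the doubly benzylic methines too weakly acidic to epimerise.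

Step 8
Reactants: 13 3-[(1R,2S)-2-{2,4-dimethoxy-6-[(E)-2-(4-methoxyphenyl)ethenyl]phenyl}-1-(3,5-dimethoxyphenyl)-2-(4-methoxyphenyl)ethyl]-4-hydroxybenzonitrile
Product: 15 3-[(1R,2S)-2-{2,4-dimethoxy-6-[(E)-2-(4-methoxyphenyl)ethenyl]phenyl}-1-(3,5-dimethoxyphenyl)-2-(4-methoxyphenyl)ethyl]-4-hydroxybenzaldehyde, via aldimine 14 (not isolated)
Conditions: i-Bu2AlH (3.5 equiv), CH2Cl2, −78 → 0 °C; aq. HCl (1 M)
Reagents that add atoms: water (O)
Why: After the first equivalent is consumed by the phenol, i-Bu2AlH adds once to the nitrile and the aldimine is hydrolysed on acidic work-up (nitrile half-reduction to the aldehyde), the stilbene and methyl ethers being inert.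

Step 9
Reactants: 15 3-[(1R,2S)-2-{2,4-dimethoxy-6-[(E)-2-(4-methoxyphenyl)ethenyl]phenyl}-1-(3,5-dimethoxyphenyl)-2-(4-methoxyphenyl)ethyl]-4-hydroxybenzaldehyde
Product: 16 3-[(1R,2S)-2-{2,4-dihydroxy-6-[(E)-2-(4-hydroxyphenyl)ethenyl]phenyl}-1-(3,5-dihydroxyphenyl)-2-(4-hydroxyphenyl)ethyl]-4-hydroxybenzaldehyde
Conditions: BBr3 (15 equiv), CH2Cl2, −78 → 23 °C; H2O
Reagents that add atoms: none
Why: BBr3 cleaves all six aryl methyl ethers (Lewis acid–base complexation, then SN2 of bromide at methyl), a demethylation that methylated hydroxystilbenes and aryl aldehydes normally survive.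

Step 10
Reactants: 16 3-[(1R,2S)-2-{2,4-dihydroxy-6-[(E)-2-(4-hydroxyphenyl)ethenyl]phenyl}-1-(3,5-dihydroxyphenyl)-2-(4-hydroxyphenyl)ethyl]-4-hydroxybenzaldehyde
Product: 18 vitisinol B, via quinone methide 17 (not isolated)
Conditions: FeCl3·6H2O (2.2 equiv, slow addition), acetone, 2 mM, 23 °C
Reagents that add atoms: none
Why: Two one-electron oxidations by FeCl3 (trivalent iron going to divalent iron) should convert the 4-hydroxystilbene into its phenoxyl radical and then into the phenoxonium/para-quinone-methide cation whose charge sits on the stilbene carbon attached to ring B (the future C3); C3a of ring A attacks it, rearomatisation gives quinone methide 17, and the ortho hydroxyl of ring A then adds to the quinone-methide carbon (C2). The closest known reaction type is the oxidative coupling of 4-hydroxystilbenes with a resorcinol ring to ε-viniferin-type 2,3-diaryl-2,3-dihydrobenzofurans (a formal [3+2] annulation), here run intramolecularly. The seven-membered carbocycle closes in a 7-exo-trig Friedel–Crafts mode (the attacked C=C lies outside the new ring) and the dihydrofuran in a 5-exo-trig oxa-1,6-addition. The new C3 centre is controlled by Cb: the quinone-methide arm should take the position anti to the 4-hydroxyphenyl group of Cb across the ring B edge; C2 is set trans to the ring B substituent on C3 by the reversible oxa-Michael addition (the thermodynamic trans-2,3-diaryl arrangement). The step needs oxidation of the one stilbene-conjugated phenol among seven (its radical is delocalised over the stilbene, so it has the lowest oxidation potential), carbon attack by ring A (only the two equivalent ortho carbons of the symmetric 3,5-dihydroxyphenyl ring can reach C3), and ring closure faster than bimolecular radical coupling (high dilution, slow addition of oxidant).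

**Compound list**

1 | 3-formyl-4-hydroxybenzonitrile | N#Cc1ccc(O)c(C=O)c1 | starting material
2 | 4-methoxybenzyl chloride | COc1ccc(CCl)cc1 | starting material
3 | 3-formyl-4-[(4-methoxybenzyl)oxy]benzonitrile | N#Cc1ccc(OCc2ccc(OC)cc2)c(C=O)c1 | intermediate
4 | 3,5-dimethoxyphenylmagnesium chloride (THF solution) | COc1cc(OC)cc([Mg]Cl)c1 | starting material
5 | rac-3-[(3,5-dimethoxyphenyl)(hydroxy)methyl]-4-[(4-methoxybenzyl)oxy]benzonitrile | N#Cc1ccc(OCc2ccc(OC)cc2)c(C(O)c2cc(OC)cc(OC)c2)c1 | intermediate
6 | 3-(3,5-dimethoxybenzoyl)-4-[(4-methoxybenzyl)oxy]benzonitrile | N#Cc1ccc(OCc2ccc(OC)cc2)c(C(=O)c2cc(OC)cc(OC)c2)c1 | intermediate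
7 | 3-[(3,5-dimethoxyphenyl)(hydrazinylidene)methyl]-4-[(4-methoxybenzyl)oxy]benzonitrile (E/Z mixture) | N#Cc1ccc(OCc2ccc(OC)cc2)c(C(=NN)c2cc(OC)cc(OC)c2)c1 | intermediate
8 | 3-[diazo(3,5-dimethoxyphenyl)methyl]-4-[(4-methoxybenzyl)oxy]benzonitrile (formed in the flask) | N#Cc1ccc(OCc2ccc(OC)cc2)c(C(=[N+]=[N-])c2cc(OC)cc(OC)c2)c1 | intermediate
9 | (2S,3R)-3-(3,5-dimethoxyphenyl)-2-(4-methoxyphenyl)-2,3-dihydro-1-benzofuran-5-carbonitrile (cis) | N#Cc1ccc2O[C@H](c3ccc(OC)cc3)[C@H](c3cc(OC)cc(OC)c3)c2c1 | intermediate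
10 | diethyl (3,5-dimethoxybenzyl)phosphonate | CCOP(=O)(OCC)Cc1cc(OC)cc(OC)c1 | starting material
11 | diethyl {2-[(1S,2R)-2-(5-cyano-2-hydroxyphenyl)-2-(3,5-dimethoxyphenyl)-1-(4-methoxyphenyl)ethyl]-3,5-dimethoxybenzyl}phosphonate | N#Cc1ccc(O)c(c1)[C@@H](c1cc(OC)cc(OC)c1)[C@@H](c1ccc(OC)cc1)c1c(OC)cc(OC)cc1CP(=O)(OCC)OCC | intermediate
12 | 4-methoxybenzaldehyde | COc1ccc(C=O)cc1 | starting material
13 | 3-[(1R,2S)-2-{2,4-dimethoxy-6-[(E)-2-(4-methoxyphenyl)ethenyl]phenyl}-1-(3,5-dimethoxyphenyl)-2-(4-methoxyphenyl)ethyl]-4-hydroxybenzonitrile | N#Cc1ccc(O)c(c1)[C@@H](c1cc(OC)cc(OC)c1)[C@@H](c1ccc(OC)cc1)c1c(OC)cc(OC)cc1/C=C/c1ccc(OC)cc1 | intermediate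
14 | primary aldimine of 15 (C≡N of 13 reduced to CH=NH; formed in the flask) | N=Cc1ccc(O)c(c1)[C@@H](c1cc(OC)cc(OC)c1)[C@@H](c1ccc(OC)cc1)c1c(OC)cc(OC)cc1/C=C/c1ccc(OC)cc1 | intermediate
15 | 3-[(1R,2S)-2-{2,4-dimethoxy-6-[(E)-2-(4-methoxyphenyl)ethenyl]phenyl}-1-(3,5-dimethoxyphenyl)-2-(4-methoxyphenyl)ethyl]-4-hydroxybenzaldehyde | O=Cc1ccc(O)c(c1)[C@@H](c1cc(OC)cc(OC)c1)[C@@H](c1ccc(OC)cc1)c1c(OC)cc(OC)cc1/C=C/c1ccc(OC)cc1 | intermediate
16 | 3-[(1R,2S)-2-{2,4-dihydroxy-6-[(E)-2-(4-hydroxyphenyl)ethenyl]phenyl}-1-(3,5-dihydroxyphenyl)-2-(4-hydroxyphenyl)ethyl]-4-hydroxybenzaldehyde | O=Cc1ccc(O)c(c1)[C@@H](c1cc(O)cc(O)c1)[C@@H](c1ccc(O)cc1)c1c(O)cc(O)cc1/C=C/c1ccc(O)cc1 | intermediate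
17 | ring-closed para-quinone methide: (5S,10R,11S)-10,11-dihydro-5H-dibenzo[a,d][7]annulene with hydroxyls at C1, C3, C6 and C8, the (4-oxocyclohexa-2,5-dien-1-ylidene)methyl arm on C5, the 5-formyl-2-hydroxyphenyl group on C10 and the 4-hydroxyphenyl group on C11 (formed in the flask) | O=Cc1ccc(O)c([C@H]2c3cc(O)cc(O)c3[C@H](c3cc(O)cc(O)c3[C@@H]2c2ccc(O)cc2)C=C2C=CC(=O)C=C2)c1 | intermediate
18 | vitisinol B | O=Cc1ccc(O)c([C@H]2c3cc(O)cc4c3[C@H](c3cc(O)cc(O)c3[C@@H]2c2ccc(O)cc2)[C@@H](c2ccc(O)cc2)O4)c1 | target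

**Count and risks**

Total steps: 10. Longest linear sequence: 10 steps (1 → 18); all coupling partners (2, 4, 10, 12) are commercial.

Steps most likely to fail:

1. Step 10. Bimolecular coupling of the phenoxyl radical or oxidation at another phenol may outrun the seven-membered ring closure, and the facial selectivity at C3 may be poor. The fallback is a polar, non-oxidative closure that sets out from 13 and comes back to the route at 18. Epoxidation of the stilbene with dimethyldioxirane (acetone, 0 °C) would give the trans-epoxide F1. Oxidative opening with DMSO and BF3·OEt2 (DMSO attacks the 4-methoxybenzylic carbon) would give the α-hydroxy ketone F2, with the hydroxyl on the carbon attached to ring B. TfOH in (CF3)2CHOH would then close the seven-membered ring by intramolecular Friedel–Crafts alkylation of ring A to the ring ketone F3, whose α-keto methine (C3) can equilibrate to the more stable epimer. Excess i-Bu2AlH would reduce ketone and nitrile in one flask, through the hydroxy aldimine F4, to the hydroxy aldehyde F5. BBr3 would finally remove the methyl groups and close the dihydrofuran by attack of the ring A oxygen on the 4-oxybenzylic cation (trans), giving 18.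

2. Step 6. The capture of the benzylic cation may show poor facial selectivity; loss and return of the neighbouring proton may erode the Ca centre; the arene may be attacked between its two methoxy groups; and the electron-rich ring of 9 may alkylate itself. The fallback is a stereospecific cross-coupling that sets out from 9 and comes back to the route at 13, bypassing 11. Trifluoroacetic acid in CH2Cl2 would equilibrate 9 to the trans ether F6. Horner–Wadsworth–Emmons reaction of commercial 2-bromo-3,5-dimethoxybenzaldehyde with commercial diethyl (4-methoxybenzyl)phosphonate would give the bromostilbene F7, and Mg/LiCl in THF would convert it into the Grignard reagent F8. Nickel-catalysed Kumada coupling of F8 with the benzylic ether F6 (Ni(dppe)Cl2, toluene/THF) would open the C2–O bond with inversion and give 13 after acidic work-up.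

3. Step 9. HBr and the boron Lewis acid may trigger cationic cyclisation or oligomerisation through the electron-rich stilbene, or attack the aldehyde, during the sixfold demethylation. The fallback moves the deprotection in front of the nitrile reduction and runs it under basic, nucleophilic conditions; it sets out from 13 and comes back to the route at 16. NaSEt in DMF at 130 °C (SN2 of thiolate at methyl) would give the heptahydroxy nitrile F9, and excess i-Bu2AlH followed by acidic work-up would give 16 through the aldimine F10.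

Further compounds
F1 | step 10 | trans-epoxide of 13 (oxirane in place of the stilbene C=C, both oxirane diastereomers) | N#Cc1ccc(O)c(c1)[C@@H](c1cc(OC)cc(OC)c1)[C@@H](c1ccc(OC)cc1)c1c(OC)cc(OC)cc1C1OC1c1ccc(OC)cc1
F2 | step 10 | 3-[(1R,2S)-2-{2-[1-hydroxy-2-(4-methoxyphenyl)-2-oxoethyl]-4,6-dimethoxyphenyl}-1-(3,5-dimethoxyphenyl)-2-(4-methoxyphenyl)ethyl]-4-hydroxybenzonitrile (carbinol epimers) | N#Cc1ccc(O)c(c1)[C@@H](c1cc(OC)cc(OC)c1)[C@@H](c1ccc(OC)cc1)c1c(OC)cc(OC)cc1C(O)C(=O)c1ccc(OC)cc1
F3 | step 10 | seven-membered-ring ketone: tetramethoxy-10,11-dihydro-5H-dibenzo[a,d][7]annulene with a 4-methoxybenzoyl group on C5, the 5-cyano-2-hydroxyphenyl group on C10 and the 4-methoxyphenyl group on C11 | N#Cc1ccc(O)c([C@H]2c3cc(OC)cc(OC)c3[C@H](c3cc(OC)cc(OC)c3[C@@H]2c2ccc(OC)cc2)C(=O)c2ccc(OC)cc2)c1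
F4 | step 10 | hydroxy aldimine from F3 (ketone reduced to carbinol, nitrile to CH=NH; carbinol epimers) | N=Cc1ccc(O)c([C@H]2c3cc(OC)cc(OC)c3[C@H](c3cc(OC)cc(OC)c3[C@@H]2c2ccc(OC)cc2)C(O)c2ccc(OC)cc2)c1
F5 | step 10 | hydroxy aldehyde from F4 (CH=NH hydrolysed to CHO; carbinol epimers) | O=Cc1ccc(O)c([C@H]2c3cc(OC)cc(OC)c3[C@H](c3cc(OC)cc(OC)c3[C@@H]2c2ccc(OC)cc2)C(O)c2ccc(OC)cc2)c1
F6 | step 6 | (2R,3R)-3-(3,5-dimethoxyphenyl)-2-(4-methoxyphenyl)-2,3-dihydro-1-benzofuran-5-carbonitrile (trans) | N#Cc1ccc2O[C@@H](c3ccc(OC)cc3)[C@H](c3cc(OC)cc(OC)c3)c2c1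
F7 | step 6 | 2-bromo-1,5-dimethoxy-3-[(E)-2-(4-methoxyphenyl)ethenyl]benzene | COc1ccc(/C=C/c2cc(OC)cc(OC)c2Br)cc1
F8 | step 6 | {2,4-dimethoxy-6-[(E)-2-(4-methoxyphenyl)ethenyl]phenyl}magnesium bromide | COc1ccc(/C=C/c2cc(OC)cc(OC)c2[Mg]Br)cc1
F9 | step 9 | 3-[(1R,2S)-2-{2,4-dihydroxy-6-[(E)-2-(4-hydroxyphenyl)ethenyl]phenyl}-1-(3,5-dihydroxyphenyl)-2-(4-hydroxyphenyl)ethyl]-4-hydroxybenzonitrile | N#Cc1ccc(O)c(c1)[C@@H](c1cc(O)cc(O)c1)[C@@H](c1ccc(O)cc1)c1c(O)cc(O)cc1/C=C/c1ccc(O)cc1
F10 | step 9 | primary aldimine from F9 (C≡N reduced to CH=NH) | N=Cc1ccc(O)c(c1)[C@@H](c1cc(O)cc(O)c1)[C@@H](c1ccc(O)cc1)c1c(O)cc(O)cc1/C=C/c1ccc(O)cc1
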